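(The rate constants are those of an exercise; no experiment stands behind them.)

Count in hours, and two of the fates of L become directly comparable.

    L + X.L → L.X.L (k1 = 0.00123 M⁻¹ s⁻¹)
    X + L → D, rate k2*[X] as long as [L] is above zero (k2 = 8.58 × 10⁻⁵ s⁻¹)
    L → Q (k3 = 1.71 × 10⁻⁴ s⁻¹)
    X + L → X.L (k4 = 0.00768 M⁻¹ s⁻¹)

common to all: time 3.0 h

| charge | X | L | remark |
|---|---|---|---|
| ochre | 0.050 M | 1.10 equiv (fed, over 30 min) | all else is in the flask from the start; the feed brings no volume worth counting |
| amber | 0.050 M | 1.10 equiv (in portions, 5, over 2.0 h) | first portion at the start, last at 2.0 h |
| grey | 0.050 M (fed, over 2.0 h) | 1.10 equiv | all else is in the flask from the start; the feed brings no volume worth counting |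
| violet | 0.050 M | 1.10 equiv (fed, over 2.0 h) | all else is in the flask from the start; the feed brings no volume worth counting |
| red | 0.050 M | 1.10 equiv | everything together at the start |

* the flask with the highest amount of X.L, in percent of the X charged ("all alike" if they lie within 1.5 percentage points) (ochre / amber / grey / violet / red / all alike)
* final X.L, as a percentage of the X charged, in ochre
* final X.L, as a percentage of the X charged, in amber
* final X.L, as a percentage of the X charged, in grey
* final X.L, as a percentage of the X charged, in violet
* final X.L, as a percentage of the X charged, in red

1. Let x be the fraction of the charged X still free. L → Q gives L a lifetime of 1.62 h, while X + L → X.L takes L in a time of 0.723 h when x stands at one.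

2. Both steps are first order in L, so L cancels from their ratio, which is S·x. Here S = 2.25, the link-to-loss ratio, is a selectivity factor for L.

3. In red x starts at one, so at the start the link step outruns the loss by S.

4. In grey, X enters at 0.500 h⁻¹ as a fraction of its charge and leaves by links and rings. With L held at its charge, this linear equation integrates to a rise towards x = 0.273, with a time constant of 0.547 h. L falls meanwhile, so this x is a low figure.

5. Grey's ratio is then 0.614, smaller than red's starting value. I commit to red above grey in X.L, and to no percentage.

6. The forecast names red, with red 41%, ochre 39%, violet 27%, amber 26.5% and grey 25%, holding that “keeping both X and L concentrated from the start favours X.L”.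

7. The simulation puts red highest: red 43.7%, ochre 39.3%, amber 27.1%, violet 27.0%, grey 25.0%.

8. The mean X read in grey over the first 2.0 h is 0.0147 M, so x averages 0.294 and S times that is 0.661; in red the mean over that time is 0.0222 M, which gives 0.999. Grey ends with more Q than red, 0.0297 M against 0.0165 M. Striking out L → Q narrows the gap between red and grey from 19 percentage points to 4.5 points, the largest single effect among the steps struck out.

9. In a neighbour flask, like red but with 0.20 M of X and the equivalents held, S becomes 8.98, so X.L should climb above red's. It ends at 62.5%.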